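## The problem

The target is a 1,4-dihydroxypyridin-2(1H)-one whose ring carbons C3 and C5 carry the two halves of the molecule. C3 is acylated by an all-E deca-2,4,6-trienoyl chain that ends in the only stereogenic centre, C8'' (R, bearing ethyl and hydroxymethyl). C5 is bonded to C1' of a cyclohexane, a fully substituted carbinol whose hydroxyl is cis to the secondary hydroxyl on C4'. The cyclohexane is achiral (C1' and C4' lie on a mirror plane) and sits more than ten bonds from C8'', so neither element can steer the other: C8'' must come from a reagent-controlled step and the cis-1,4 relation from the way the two ring oxygens are introduced. Three groups limit the late chemistry. The trienone is reduced by hydrogenation, attacked by peracids, nucleophiles and strong base, and isomerised by light. The N–OH group has a reducible N–O bond and is a chelating acid. The C1' alcohol is tertiary and conjugated through C5=C6 with the ring nitrogen, so it ionises under acid and gives the cyclohexene. Hydrogenolysis and strong protic or Lewis acids are therefore excluded at the end, every group that reaches the last step has to leave with fluoride, and the N–O bond has to exist before the chain is attached, because no N-oxidant would spare the triene. The feature that opens the plan is the pair of oxygens on C1' and C4': they are 1,4 and cis on a six-membered carbocycle, which is what an O–O bridge across the termini of a cyclohexa-1,3-diene (C1'=C2'–C3'=C4', pyridyl on C1') leaves behind once C2'=C3' is saturated and the peroxide is reduced.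

## Retrosynthesis

No skeletal bond is cut first. Target 37 is traced to 36, in which every hydroxyl carries a silicon-based group: triethylsilyl on O1' and O4', tert-butyldimethylsilyl on the chain oxygen, 2-(trimethylsilyl)ethyl on O4 and [2-(trimethylsilyl)ethoxy]methyl on the N-oxygen. The neighbouring choice, benzyl ethers kept to the end, would leave only by hydrogenolysis (lost triene) or by a strong Lewis acid (lost C1' carbinol). One fluoride treatment asks nothing of either group. It must cleave Si–O bonds and fragment the two β-silylethyl groups, which is reasonable because both pyridone oxygens are good leaving groups.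

The bond between C3 and the ketone carbon C1'' is cut next: 36 comes from carbinol 35 by oxidation, and 35 from 3-iodopyridone 20 and trienal 33. Against this stand acylation of a hydroxypyridone (poor control of O- versus C-acylation with a trienoyl donor) and growth of the chain on the heterocycle (more steps on the valuable half). The cut gives two fragments of similar size, each with one stereochemical element. The forward reaction has to metalate C3 without disturbing the N–O acetal and add 1,2 to a conjugated aldehyde; the new carbinol centre is of no consequence.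

Trienal 33 is the oxidation-level adjustment (through alcohol 32) of trienoate 31. Cutting C4''=C5'' gives enal 29 and the four-carbon phosphonate 30. Cutting C6''=C7'' gives aldehyde 28, made in the flask from alcohol 26, and the two-carbon ylide 27. Stabilised phosphorus reagents are preferred to cross-couplings of vinyl metals because each sets an E alkene under conditions that leave the α-branched centre alone, and both reagents are purchased. The α-stereogenic aldehyde 28 must not be stored.

C8'' is traced through 26, 25 and 24 to imide 23, made from oxazolidinone 21 and butanoyl chloride 22. The bond cut is the one between C8'' and the hydroxymethyl carbon, formed by adding a one-carbon electrophile to the enolate of 23 under control of the auxiliary. Desymmetrisation of the prochiral diol was the alternative; the auxiliary route is chosen because its facial sense is predictable. The new hydroxyl must be silylated (25) before the auxiliary is removed, otherwise the product would be an achiral diol.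

Iodide 20 is simplified by removing iodine from C3 (19), then by exchanging the N–O acetal for the N–O benzyl ether (18, 17). The N–O bond itself is traced to N-oxide 16 and pyridine 15 through a 1,4 shift of benzyl from O2 to the N-oxide oxygen. This places the N–O bond, the pyridone carbonyl and a nucleophilic C3 in two steps from a pyridine. The benzyl group is exchanged at 17, where the molecule holds neither an alkene nor iodine, so hydrogenolysis is safe. O4 carries its β-silylethyl group from the start so that only one group has to be exchanged and no O2/O4 ambiguity arises in an alkylation.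

Bis-silyl ether 15 comes from diol 14, and 14 from saturated peroxide 13 by reduction of the O–O bond; 13 comes from bicyclic alkene 12 by concerted hydrogen transfer. The alkene is saturated first so that the C1' oxygen is never tertiary, allylic and free at the same time. Both steps leave the two C–O bonds untouched, so the cis relation of 12 is carried into 14.

The key cut removes the O–O bridge of 12: the C1'–O and C4'–O bonds are cut together to give diene 10 and dioxygen 11 (as singlet oxygen). The nearest alternative, adding a 5-metalated pyridine to a 4-oxygenated cyclohexanone, makes the C5–C1' bond and the carbinol at once but leaves cis against trans to the facial preference of the ketone. Here the bridge can only span one face. Precursor 10 has no stereocentre and no oxygen on the carbocycle. The forward reaction must be a [4+2] addition, not an ene reaction, and must leave the heteroarene alone.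

Diene 10 is cut at the C5–C1' bond into the pyridyl boronate 9 (from bromide 5 and diboron 8) and dienyl triflate 7, which comes from cyclohexenone 6. Bromide 5 is cut at its two C–O bonds to 3 and benzyl alcohol 4, and 3 to dichloride 1 and silyl alcohol 2. The bromine of 1 already marks C5, and the two chlorides differ enough in reactivity to take two different alkoxides in sequence.

## Roads not taken

Alternative 1: The pyridone C4–C5 bond is cut and the six-membered heterocycle is traced to a five-membered tetramic acid, A1, whose side-chain carbon (between the ring carbon next to nitrogen and C1' of the protected cyclohexane) carries a xanthate. In the forward sense a radical at that carbon adds to the ring ketone, the cyclopropyloxy radical opens the other way, and the ring grows by one carbon to piperidine-2,4-dione A2.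
- Merits: it follows the presumed biogenetic ring expansion, makes the C4–C5 bond and the six-membered ring in one step, and starts from an amino-acid-type building block of a class that is easily acylated at C3.
- Weak points: A1 already contains the quaternary carbinol and the cis-1,4 oxygens, so the stereochemical problem of the carbocycle is only moved into the synthesis of a β-branched amino acid. The 3-exo addition to a carbonyl is reversible and competes with simple reduction of the radical. A2 is two oxidation levels from the target ring (dehydrogenation, then N-hydroxylation of a lactam N–H, for which only inefficient silylation/peroxometal procedures are known), and the C5 stereocentre it creates is destroyed.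
- Comparison: this is the more original road and would be the better one if the aim were to test the biogenetic idea. It is longer to material of the type of 20 and rests on several unproven steps. The chosen plan sets against it a purchased pyridine (1), an N–O bond made by a known oxidation and shift (steps 9 and 10) and a carbocycle whose configuration is fixed by the key step.

Alternative 2: The bonds C3–C1'' and C1''–C2'' are cut together. 3-Iodopyridone A4, a one-carbon carbonyl unit and trienylstannane A3 are joined by zerovalent palladium (oxidative addition into C3–I, carbonyl insertion, transfer of the trienyl group from tin) to give the protected trienoyl pyridone A5.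
- Merits: no ring closure is needed, the union takes one step where the chosen plan takes two (steps 22 and 23), the ketone level is reached directly, and the free C1' hydroxyl is tolerated, so a silylation would be saved. In step economy at the fragment union this road is better.
- Weak points: carbonyl insertion at an iodide flanked by two ortho substituents is slow, and direct coupling without insertion competes. A3 is a light- and acid-sensitive trienyl tin compound that costs as many steps as 33, and tin residues must be removed from a chelating product. A5 still carries two benzyl ethers, which cannot leave by hydrogenolysis beside the triene, only with a strong Lewis acid that the C1' carbinol will not survive.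
- Comparison: this road is an end-game and says nothing on how the cis-1,4-diol is made, so it is a substitute for steps 22 and 23, not a rival to the key step. It is kept as the fallback for step 22, applied to 20, where the benzyl problem does not arise. Against its one-step advantage the chosen plan sets tin-free chemistry and an aldehyde addition that does not depend on the rate of an insertion.

Alternative 3: The bonds C1'–C2' and C1'–C6' are cut. Nicotinate ester A6 takes up both ends of the ketal-bearing pentane-1,5-diyl bis-Grignard reagent A7, closing the cyclohexane by a [5+1] annulation and giving the tertiary carbinol A8 with C4' as its ketal.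
- Merits: the carbocycle and the C1' carbinol arise in one operation from an ester. The way to a C1' carbinol is shorter than the coupling, photooxygenation and two reductions of the chosen plan (steps 4 to 7), and no peroxide is handled. In step count to the carbinol this road is better.
- Weak points: A7 has oxygen γ to both carbon–magnesium bonds and is prone to 1,3-elimination and to coupling while it forms. The dihalide behind A7 and the ester A6 each need several steps. A8 has no C4' stereocentre, so the ketal must be hydrolysed with acid next to the ionisable C1' carbinol and the ketone reduced; the cis relation then rests on the facial preference of a hydride for a 4,4-disubstituted cyclohexanone, which means a ratio and a separation.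
- Comparison: shorter on paper. The chosen plan sets against it that the cis-1,4 relation in 12 is enforced by the O–O bridge with no isomer to remove, and that between 12 and 14 the C1' oxygen meets no acid stronger than acetic acid.

Key step: step 5

Remark: C1' and C4' are pseudoasymmetric centres of an achiral cis-1,4-disubstituted ring (both oxygens on one face), so 12 may be racemic and only C8'' needs absolute control; locants are N1–C6 (pyridone), C1'–C6' (cyclohexane) and C1''–C10'' (chain, C1'' the ketone carbon).

## Route

Step 1
Reactants: 1 5-bromo-2,4-dichloropyridine; 2 2-(trimethylsilyl)ethanol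
Product: 3 5-bromo-2-chloro-4-[2-(trimethylsilyl)ethoxy]pyridine
Conditions: NaH, THF, 0 °C → rt
Reagents that add atoms: none
Why: Nucleophilic aromatic substitution (addition–elimination); the alkoxide should attack C4, para to nitrogen and next to bromine, faster than C2, so one equivalent at low temperature should stop at the 4-ether, and the β-silylethyl group is chosen because it later leaves with fluoride.

Step 2
Reactants: 3 5-bromo-2-chloro-4-[2-(trimethylsilyl)ethoxy]pyridine; 4 benzyl alcohol
Product: 5 2-(benzyloxy)-5-bromo-4-[2-(trimethylsilyl)ethoxy]pyridine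
Conditions: KOH, 18-crown-6, toluene, reflux (water removed)
Reagents that add atoms: none
Why: Second nucleophilic aromatic substitution, now at the less reactive C2 and therefore run hot; the C5 bromide is not activated for substitution and the β-silylethyl ether is stable to alkoxide, and benzyl is placed on O2 because it is the group that can later migrate to the N-oxide oxygen.

Step 3
Reactants: 6 cyclohex-2-en-1-one
Product: 7 cyclohexa-1,3-dien-1-yl trifluoromethanesulfonate
Conditions: Tf2O, 2,6-di-tert-butyl-4-methylpyridine, CH2Cl2, 0 °C → rt
Reagents that add atoms: trifluoromethanesulfonic anhydride, O=S(=O)(OS(=O)(=O)C(F)(F)F)C(F)(F)F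
Why: O-Triflation of the enone gives an oxygen-substituted allyl cation that the hindered base deprotonates at the γ-carbon, which should give the linearly conjugated dienyl triflate (thermodynamic dienol triflate formation) with the leaving group on a diene terminus.

Step 4
Reactants: 5 2-(benzyloxy)-5-bromo-4-[2-(trimethylsilyl)ethoxy]pyridine; 8 bis(pinacolato)diboron; 7 cyclohexa-1,3-dien-1-yl trifluoromethanesulfonate
Product: 10 2-(benzyloxy)-5-(cyclohexa-1,3-dien-1-yl)-4-[2-(trimethylsilyl)ethoxy]pyridine, via pyridyl pinacol boronate 9 (not isolated)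
Conditions: PdCl2(dppf), KOAc, dioxane, 90 °C; then 7, aq K3PO4, 60 °C
Reagents that add atoms: none
Why: Miyaura borylation followed in the same flask by Suzuki–Miyaura coupling; the boronate sits at a 3-pyridyl-type position and should resist protodeboronation, and the alkenyl triflate couples with retention of the position of both double bonds, so the pyridine ends up on the diene terminus C1'.

Step 5
Reactants: 10 2-(benzyloxy)-5-(cyclohexa-1,3-dien-1-yl)-4-[2-(trimethylsilyl)ethoxy]pyridine; 11 dioxygen
Product: 12 2-(benzyloxy)-5-(2,3-dioxabicyclo[2.2.2]oct-5-en-1-yl)-4-[2-(trimethylsilyl)ethoxy]pyridine (racemic)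
Conditions: O2, tetraphenylporphyrin (cat.), CH2Cl2, visible light, −20 °C
Reagents that add atoms: none
Why: The light-excited porphyrin passes its triplet energy to ground-state O2, and the singlet oxygen so formed adds in a concerted, suprafacial [4+2] cycloaddition to the ring-locked s-cis diene C1'=C2'–C3'=C4' of 10, making the C1'–O and C4'–O bonds together. The closest known reaction type is the sensitised photooxygenation of cyclohexa-1,3-dienes, 1-aryl dienes included, to 2,3-dioxabicyclo[2.2.2]oct-5-enes (α-terpinene to ascaridole is the textbook case). The only ring closed is the six-membered 1,2-dioxine; it closes by cycloaddition, both new bonds forming in the same step, and appears as the third bridge of the bicycle. C1' and C4' become stereocentres here and are controlled by the O–O tether itself: a two-atom bridge can span only one face, so the two oxygens are cis by construction, and 12 is racemic because either diene face is attacked, which does not matter since both enantiomers give the same achiral diol in step 7. The step needs [4+2] addition in preference to the ene reaction at the C5'/C6' methylenes, to [2+2] addition and to oxidation of the heteroarene; the cisoid geometry fixed by the ring, the low temperature and the electron-poor 2,4-dialkoxypyridine, which neither reacts with nor quenches singlet oxygen as a pyridone would, should secure this. The benzylic and α-silyl C–H bonds of the ether groups are inert to singlet oxygen. The fully substituted C1'–O bond is thus made without any organometallic addition to a ketone.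

Step 6
Reactants: 12 2-(benzyloxy)-5-(2,3-dioxabicyclo[2.2.2]oct-5-en-1-yl)-4-[2-(trimethylsilyl)ethoxy]pyridine
Product: 13 2-(benzyloxy)-5-(2,3-dioxabicyclo[2.2.2]octan-1-yl)-4-[2-(trimethylsilyl)ethoxy]pyridine
Conditions: KO2CN=NCO2K, AcOH, MeOH/CH2Cl2, 0 °C → rt
Reagents that add atoms: none
Why: Diimide reduction: concerted syn transfer of two hydrogens to the strained bicyclic alkene through a six-membered transition state, known to leave peroxide O–O bonds, benzyl ethers and pyridines untouched; saturating first removes the allylic activation of the C1'–O bond before it becomes a free alcohol, and the product is achiral.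

Step 7
Reactants: 13 2-(benzyloxy)-5-(2,3-dioxabicyclo[2.2.2]octan-1-yl)-4-[2-(trimethylsilyl)ethoxy]pyridine
Product: 14 cis-1-{6-(benzyloxy)-4-[2-(trimethylsilyl)ethoxy]pyridin-3-yl}cyclohexane-1,4-diol
Conditions: Zn, AcOH, CH2Cl2, rt
Reagents that add atoms: none
Why: Two-electron reductive cleavage of the peroxide O–O bond by zinc in acetic acid; neither C–O bond is broken, so the cis relation written into 12 is delivered unchanged, with the pyridyl group trans to the C4' hydroxyl.

Step 8
Reactants: 14 cis-1-{6-(benzyloxy)-4-[2-(trimethylsilyl)ethoxy]pyridin-3-yl}cyclohexane-1,4-diol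
Product: 15 2-(benzyloxy)-5-[cis-1,4-bis(triethylsilyloxy)cyclohexyl]-4-[2-(trimethylsilyl)ethoxy]pyridine
Conditions: Et3SiOTf, 2,6-lutidine, CH2Cl2, −78 → 0 °C
Reagents that add atoms: triethylsilyl trifluoromethanesulfonate, CC[Si](CC)(CC)OS(=O)(=O)C(F)(F)F
Why: Silylation with a silyl triflate, reactive enough for the tertiary as well as the secondary alcohol at low temperature, where reversible N-silylation of the benzyloxypyridine should not transfer benzyl; the ethers keep the later intermediates lipophilic, withstand the organomagnesium step and leave with fluoride.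

Step 9
Reactants: 15 2-(benzyloxy)-5-[cis-1,4-bis(triethylsilyloxy)cyclohexyl]-4-[2-(trimethylsilyl)ethoxy]pyridine
Product: 16 2-(benzyloxy)-5-[cis-1,4-bis(triethylsilyloxy)cyclohexyl]-4-[2-(trimethylsilyl)ethoxy]pyridine 1-oxide
Conditions: mCPBA, CH2Cl2, 0 °C → rt
Reagents that add atoms: 3-chloroperoxybenzoic acid, OOC(=O)c1cccc(Cl)c1
Why: Peracid N-oxidation of a pyridine; the 4-alkoxy group offsets the deactivation by the 2-alkoxy group, and the molecule holds no alkene or other oxidisable site at this stage.

Step 10
Reactants: 16 2-(benzyloxy)-5-[cis-1,4-bis(triethylsilyloxy)cyclohexyl]-4-[2-(trimethylsilyl)ethoxy]pyridine 1-oxide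
Product: 17 1-(benzyloxy)-5-[cis-1,4-bis(triethylsilyloxy)cyclohexyl]-4-[2-(trimethylsilyl)ethoxy]pyridin-2(1H)-one
Conditions: toluene, 110 °C
Reagents that add atoms: none
Why: Thermal 1,4 shift of benzyl from O2 to the N-oxide oxygen, the known sigmatropic rearrangement of 2-benzyloxypyridine N-oxides to 1-benzyloxy-2-pyridones, driven by formation of the amide carbonyl; the primary β-silylethyl group on O4 has no such path and should stay in place.

Step 11
Reactants: 17 1-(benzyloxy)-5-[cis-1,4-bis(triethylsilyloxy)cyclohexyl]-4-[2-(trimethylsilyl)ethoxy]pyridin-2(1H)-one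
Product: 18 5-[cis-1,4-bis(triethylsilyloxy)cyclohexyl]-1-hydroxy-4-[2-(trimethylsilyl)ethoxy]pyridin-2(1H)-one
Conditions: H2 (1 atm), Pd/C, EtOAc, rt
Reagents that add atoms: none
Why: Hydrogenolysis of the N–O benzyl ether, the standard release of cyclic hydroxamic acids, done here because the molecule has no alkene and no iodine yet; silyl ethers are stable in ethyl acetate and the reaction is stopped after one equivalent of hydrogen to spare the N–O bond.

Step 12
Reactants: 18 5-[cis-1,4-bis(triethylsilyloxy)cyclohexyl]-1-hydroxy-4-[2-(trimethylsilyl)ethoxy]pyridin-2(1H)-one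
Product: 19 5-[cis-1,4-bis(triethylsilyloxy)cyclohexyl]-4-[2-(trimethylsilyl)ethoxy]-1-{[2-(trimethylsilyl)ethoxy]methoxy}pyridin-2(1H)-one
Conditions: SEMCl, iPr2NEt, CH2Cl2, 0 °C → rt
Reagents that add atoms: 2-(trimethylsilyl)ethoxymethyl chloride, C[Si](C)(C)CCOCCl
Why: O-Alkylation of the acidic N–OH group of the cyclic hydroxamic acid with a chloromethyl ether; it is the only free hydroxyl, so no regiochemical question arises, and the acetal formed is stable to organomagnesium reagents and cleaved by fluoride.

Step 13
Reactants: 19 5-[cis-1,4-bis(triethylsilyloxy)cyclohexyl]-4-[2-(trimethylsilyl)ethoxy]-1-{[2-(trimethylsilyl)ethoxy]methoxy}pyridin-2(1H)-one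
Product: 20 5-[cis-1,4-bis(triethylsilyloxy)cyclohexyl]-3-iodo-4-[2-(trimethylsilyl)ethoxy]-1-{[2-(trimethylsilyl)ethoxy]methoxy}pyridin-2(1H)-one
Conditions: NIS, MeCN, rt, dark
Reagents that add atoms: N-iodosuccinimide, O=C1CCC(=O)N1I
Why: Electrophilic iodination at C3, the enol-ether carbon between the C2 carbonyl and the C4 oxygen and the most nucleophilic position of a 4-alkoxy-2-pyridone; C5 is blocked and C6 is not activated.

Step 14
Reactants: 21 (R)-4-benzyloxazolidin-2-one; 22 butanoyl chloride
Product: 23 (R)-4-benzyl-3-butanoyloxazolidin-2-one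
Conditions: n-BuLi, THF, −78 °C; then 22, −78 → 0 °C
Reagents that add atoms: none
Why: N-Acylation of the lithiated oxazolidinone with an acid chloride, the standard preparation of an Evans imide; the auxiliary stereocentre is not touched.

Step 15
Reactants: 23 (R)-4-benzyl-3-butanoyloxazolidin-2-one
Product: 24 (R)-4-benzyl-3-[(2S)-2-(hydroxymethyl)butanoyl]oxazolidin-2-one
Conditions: TiCl4, iPr2NEt, CH2Cl2, 0 °C; then 1,3,5-trioxane, TiCl4, 0 °C
Reagents that add atoms: 1,3,5-trioxane, C1OCOCO1
Why: Evans titanium-enolate hydroxymethylation: the chelated Z-enolate is attacked by formaldehyde, released from trioxane by TiCl4, on the face opposite the benzyl group of the (R)-auxiliary, which sets the new centre as 2S, the arrangement that becomes 8''R in the target.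

Step 16
Reactants: 24 (R)-4-benzyl-3-[(2S)-2-(hydroxymethyl)butanoyl]oxazolidin-2-one
Product: 25 (R)-4-benzyl-3-[(2S)-2-{[(tert-butyldimethylsilyl)oxy]methyl}butanoyl]oxazolidin-2-one
Conditions: tBuMe2SiCl, imidazole, DMF, rt
Reagents that add atoms: tert-butyldimethylsilyl chloride, CC(C)(C)[Si](C)(C)Cl
Why: Silylation of the primary alcohol; it must precede removal of the auxiliary, because reduction of the free hydroxy imide would give an achiral 1,3-diol, and the silyl ether then lasts until the final fluoride step.

Step 17
Reactants: 25 (R)-4-benzyl-3-[(2S)-2-{[(tert-butyldimethylsilyl)oxy]methyl}butanoyl]oxazolidin-2-one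
Product: 26 (2R)-2-{[(tert-butyldimethylsilyl)oxy]methyl}butan-1-ol
Conditions: LiBH4, H2O (1 equiv), Et2O, 0 °C
Reagents that add atoms: none
Why: Reductive cleavage of the imide at the exocyclic carbonyl with lithium borohydride; the stereocentre is not enolised under these conditions (the descriptor changes only through the priority rules) and the auxiliary is recovered.

Step 18
Reactants: 26 (2R)-2-{[(tert-butyldimethylsilyl)oxy]methyl}butan-1-ol; 27 (triphenylphosphoranylidene)acetaldehyde
Product: 29 (2E,4R)-4-{[(tert-butyldimethylsilyl)oxy]methyl}hex-2-enal, via silyloxymethyl butanal 28 (not isolated)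
Conditions: (COCl)2, DMSO, CH2Cl2, −78 °C; iPr2NEt; then 27, −78 → 40 °C
Reagents that add atoms: none
Why: Swern oxidation followed in the same flask by Wittig olefination with a stabilised ylide, which should give the E enal; the α-stereogenic β-silyloxy aldehyde is consumed as it forms, so it has no opportunity to epimerise or eliminate, and the saturated aldehyde reacts faster than the enal product.

Step 19
Reactants: 29 (2E,4R)-4-{[(tert-butyldimethylsilyl)oxy]methyl}hex-2-enal; 30 triethyl 4-phosphonocrotonate
Product: 31 ethyl (2E,4E,6E,8R)-8-{[(tert-butyldimethylsilyl)oxy]methyl}deca-2,4,6-trienoate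
Conditions: LiN(SiMe3)2, THF, −78 → 0 °C
Reagents that add atoms: none
Why: Vinylogous Horner–Wadsworth–Emmons olefination; the lithiated phosphonate reacts at its α-carbon and the stabilised anion favours the E alkene, and the stereocentre, now γ to the aldehyde, is not deprotonated by this weakly basic anion.

Step 20
Reactants: 31 ethyl (2E,4E,6E,8R)-8-{[(tert-butyldimethylsilyl)oxy]methyl}deca-2,4,6-trienoate
Product: 32 (2E,4E,6E,8R)-8-{[(tert-butyldimethylsilyl)oxy]methyl}deca-2,4,6-trien-1-ol
Conditions: iBu2AlH, CH2Cl2, −78 °C
Reagents that add atoms: none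
Why: 1,2-Reduction of the conjugated ester to the allylic alcohol with a dialkylaluminium hydride at low temperature; the triene and the silyl ether are not affected.

Step 21
Reactants: 32 (2E,4E,6E,8R)-8-{[(tert-butyldimethylsilyl)oxy]methyl}deca-2,4,6-trien-1-ol
Product: 33 (2E,4E,6E,8R)-8-{[(tert-butyldimethylsilyl)oxy]methyl}deca-2,4,6-trienal
Conditions: MnO2, CH2Cl2, rt, dark
Reagents that add atoms: none
Why: Manganese dioxide oxidation, selective for allylic alcohols and neutral, so the all-E geometry and the silyl ether are kept.

Step 22
Reactants: 20 5-[cis-1,4-bis(triethylsilyloxy)cyclohexyl]-3-iodo-4-[2-(trimethylsilyl)ethoxy]-1-{[2-(trimethylsilyl)ethoxy]methoxy}pyridin-2(1H)-one; 33 (2E,4E,6E,8R)-8-{[(tert-butyldimethylsilyl)oxy]methyl}deca-2,4,6-trienal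
Product: 35 5-[cis-1,4-bis(triethylsilyloxy)cyclohexyl]-3-[(2E,4E,6E,8R)-8-{[(tert-butyldimethylsilyl)oxy]methyl}-1-hydroxydeca-2,4,6-trien-1-yl]-4-[2-(trimethylsilyl)ethoxy]-1-{[2-(trimethylsilyl)ethoxy]methoxy}pyridin-2(1H)-one (both C1'' epimers), via pyridonylmagnesium chloride 34 (not isolated)
Conditions: iPrMgCl·LiCl, THF, −40 °C; then 33, −40 → 0 °C
Reagents that add atoms: none
Why: Iodine–magnesium exchange at low temperature gives a C3 arylmagnesium species held by the flanking oxygen donors, which should add 1,2 to the conjugated aldehyde (Grignard addition); the new C1'' carbinol centre forms without control, which is immaterial because it is oxidised in the next step.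

Step 23
Reactants: 35 5-[cis-1,4-bis(triethylsilyloxy)cyclohexyl]-3-[(2E,4E,6E,8R)-8-{[(tert-butyldimethylsilyl)oxy]methyl}-1-hydroxydeca-2,4,6-trien-1-yl]-4-[2-(trimethylsilyl)ethoxy]-1-{[2-(trimethylsilyl)ethoxy]methoxy}pyridin-2(1H)-one
Product: 36 5-[cis-1,4-bis(triethylsilyloxy)cyclohexyl]-3-[(2E,4E,6E,8R)-8-{[(tert-butyldimethylsilyl)oxy]methyl}deca-2,4,6-trienoyl]-4-[2-(trimethylsilyl)ethoxy]-1-{[2-(trimethylsilyl)ethoxy]methoxy}pyridin-2(1H)-one
Conditions: Dess–Martin periodinane, pyridine, CH2Cl2, 0 °C → rt
Reagents that add atoms: none
Why: Dess–Martin oxidation of a secondary carbinol that is both allylic and attached to the heteroarene; the buffered, neutral conditions leave silyl ethers, the N–O acetal and the triene geometry alone and remove the uncontrolled C1'' centre.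

Step 24
Reactants: 36 5-[cis-1,4-bis(triethylsilyloxy)cyclohexyl]-3-[(2E,4E,6E,8R)-8-{[(tert-butyldimethylsilyl)oxy]methyl}deca-2,4,6-trienoyl]-4-[2-(trimethylsilyl)ethoxy]-1-{[2-(trimethylsilyl)ethoxy]methoxy}pyridin-2(1H)-one
Product: 37 3-[(2E,4E,6E,8R)-8-(hydroxymethyl)deca-2,4,6-trienoyl]-1,4-dihydroxy-5-(cis-1,4-dihydroxycyclohexyl)pyridin-2(1H)-one
Conditions: Bu4NF, THF, 0 °C → rt; aqueous work-up at pH 5
Reagents that add atoms: none
Why: Global fluoride deprotection: the three silyl ethers are cleaved at Si–O, the β-silylethyl group on O4 leaves by β-elimination (ethene) and the N–O acetal by fragmentation (ethene and formaldehyde), both helped by the acidity of the pyridone oxygens they release; no acid and no hydrogen are involved, so the C1' carbinol and the trienone should survive.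

## Compound list

1 | 5-bromo-2,4-dichloropyridine | Clc1cc(Cl)c(Br)cn1 | starting material
2 | 2-(trimethylsilyl)ethanol | C[Si](C)(C)CCO | starting material
3 | 5-bromo-2-chloro-4-[2-(trimethylsilyl)ethoxy]pyridine | C[Si](C)(C)CCOc1cc(Cl)ncc1Br | intermediate
4 | benzyl alcohol | OCc1ccccc1 | starting material
5 | 2-(benzyloxy)-5-bromo-4-[2-(trimethylsilyl)ethoxy]pyridine | C[Si](C)(C)CCOc1cc(OCc2ccccc2)ncc1Br | intermediate
6 | cyclohex-2-en-1-one | O=C1C=CCCC1 | starting material
7 | cyclohexa-1,3-dien-1-yl trifluoromethanesulfonate | O=S(=O)(OC1=CC=CCC1)C(F)(F)F | intermediate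
8 | bis(pinacolato)diboron | CC1(C)OB(OC1(C)C)B1OC(C)(C)C(C)(C)O1 | starting material
9 | 2-(benzyloxy)-5-(4,4,5,5-tetramethyl-1,3,2-dioxaborolan-2-yl)-4-[2-(trimethylsilyl)ethoxy]pyridine (formed in the flask, not isolated) | C[Si](C)(C)CCOc1cc(OCc2ccccc2)ncc1B1OC(C)(C)C(C)(C)O1 | intermediate
10 | 2-(benzyloxy)-5-(cyclohexa-1,3-dien-1-yl)-4-[2-(trimethylsilyl)ethoxy]pyridine | C[Si](C)(C)CCOc1cc(OCc2ccccc2)ncc1C1=CC=CCC1 | intermediate
11 | dioxygen (reacts as singlet oxygen) | O=O | starting material
12 | 2-(benzyloxy)-5-(2,3-dioxabicyclo[2.2.2]oct-5-en-1-yl)-4-[2-(trimethylsilyl)ethoxy]pyridine (racemic, one enantiomer drawn) | C[Si](C)(C)CCOc1cc(OCc2ccccc2)ncc1[C@]12CC[C@H](C=C1)OO2 | intermediate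
13 | 2-(benzyloxy)-5-(2,3-dioxabicyclo[2.2.2]octan-1-yl)-4-[2-(trimethylsilyl)ethoxy]pyridine | C[Si](C)(C)CCOc1cc(OCc2ccccc2)ncc1C12CCC(CC1)OO2 | intermediate
14 | cis-1-{6-(benzyloxy)-4-[2-(trimethylsilyl)ethoxy]pyridin-3-yl}cyclohexane-1,4-diol | C[Si](C)(C)CCOc1cc(OCc2ccccc2)ncc1[C@]1(O)CC[C@@H](O)CC1 | intermediate
15 | 2-(benzyloxy)-5-[cis-1,4-bis(triethylsilyloxy)cyclohexyl]-4-[2-(trimethylsilyl)ethoxy]pyridine | C[Si](C)(C)CCOc1cc(OCc2ccccc2)ncc1[C@]1(O[Si](CC)(CC)CC)CC[C@@H](O[Si](CC)(CC)CC)CC1 | intermediate
16 | 2-(benzyloxy)-5-[cis-1,4-bis(triethylsilyloxy)cyclohexyl]-4-[2-(trimethylsilyl)ethoxy]pyridine 1-oxide | C[Si](C)(C)CCOc1cc(OCc2ccccc2)[n+]([O-])cc1[C@]1(O[Si](CC)(CC)CC)CC[C@@H](O[Si](CC)(CC)CC)CC1 | intermediate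
17 | 1-(benzyloxy)-5-[cis-1,4-bis(triethylsilyloxy)cyclohexyl]-4-[2-(trimethylsilyl)ethoxy]pyridin-2(1H)-one | C[Si](C)(C)CCOc1cc(=O)n(OCc2ccccc2)cc1[C@]1(O[Si](CC)(CC)CC)CC[C@@H](O[Si](CC)(CC)CC)CC1 | intermediate
18 | 5-[cis-1,4-bis(triethylsilyloxy)cyclohexyl]-1-hydroxy-4-[2-(trimethylsilyl)ethoxy]pyridin-2(1H)-one | C[Si](C)(C)CCOc1cc(=O)n(O)cc1[C@]1(O[Si](CC)(CC)CC)CC[C@@H](O[Si](CC)(CC)CC)CC1 | intermediate
19 | 5-[cis-1,4-bis(triethylsilyloxy)cyclohexyl]-4-[2-(trimethylsilyl)ethoxy]-1-{[2-(trimethylsilyl)ethoxy]methoxy}pyridin-2(1H)-one | C[Si](C)(C)CCOCOn1cc([C@]2(O[Si](CC)(CC)CC)CC[C@@H](O[Si](CC)(CC)CC)CC2)c(OCC[Si](C)(C)C)cc1=O | intermediate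
20 | 5-[cis-1,4-bis(triethylsilyloxy)cyclohexyl]-3-iodo-4-[2-(trimethylsilyl)ethoxy]-1-{[2-(trimethylsilyl)ethoxy]methoxy}pyridin-2(1H)-one | C[Si](C)(C)CCOCOn1cc([C@]2(O[Si](CC)(CC)CC)CC[C@@H](O[Si](CC)(CC)CC)CC2)c(OCC[Si](C)(C)C)c(I)c1=O | intermediate
21 | (R)-4-benzyloxazolidin-2-one | O=C1N[C@H](Cc2ccccc2)CO1 | starting material
22 | butanoyl chloride | CCCC(Cl)=O | starting material
23 | (R)-4-benzyl-3-butanoyloxazolidin-2-one | CCCC(=O)N1[C@H](Cc2ccccc2)COC1=O | intermediate
24 | (R)-4-benzyl-3-[(2S)-2-(hydroxymethyl)butanoyl]oxazolidin-2-one | CC[C@@H](CO)C(=O)N1[C@H](Cc2ccccc2)COC1=O | intermediate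
25 | (R)-4-benzyl-3-[(2S)-2-{[(tert-butyldimethylsilyl)oxy]methyl}butanoyl]oxazolidin-2-one | CC[C@@H](CO[Si](C)(C)C(C)(C)C)C(=O)N1[C@H](Cc2ccccc2)COC1=O | intermediate
26 | (2R)-2-{[(tert-butyldimethylsilyl)oxy]methyl}butan-1-ol | CC[C@@H](CO[Si](C)(C)C(C)(C)C)CO | intermediate
27 | (triphenylphosphoranylidene)acetaldehyde | O=CC=P(c1ccccc1)(c1ccccc1)c1ccccc1 | starting material
28 | (2S)-2-{[(tert-butyldimethylsilyl)oxy]methyl}butanal (formed in the flask, not isolated) | CC[C@@H](CO[Si](C)(C)C(C)(C)C)C=O | intermediate
29 | (2E,4R)-4-{[(tert-butyldimethylsilyl)oxy]methyl}hex-2-enal | CC[C@@H](CO[Si](C)(C)C(C)(C)C)/C=C/C=O | intermediate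
30 | triethyl 4-phosphonocrotonate (ethyl (2E)-4-(diethoxyphosphoryl)but-2-enoate) | CCOC(=O)/C=C/CP(=O)(OCC)OCC | starting material
31 | ethyl (2E,4E,6E,8R)-8-{[(tert-butyldimethylsilyl)oxy]methyl}deca-2,4,6-trienoate | CC[C@@H](CO[Si](C)(C)C(C)(C)C)/C=C/C=C/C=C/C(=O)OCC | intermediate
32 | (2E,4E,6E,8R)-8-{[(tert-butyldimethylsilyl)oxy]methyl}deca-2,4,6-trien-1-ol | CC[C@@H](CO[Si](C)(C)C(C)(C)C)/C=C/C=C/C=C/CO | intermediate
33 | (2E,4E,6E,8R)-8-{[(tert-butyldimethylsilyl)oxy]methyl}deca-2,4,6-trienal | CC[C@@H](CO[Si](C)(C)C(C)(C)C)/C=C/C=C/C=C/C=O | intermediate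
34 | {5-[cis-1,4-bis(triethylsilyloxy)cyclohexyl]-2-oxo-4-[2-(trimethylsilyl)ethoxy]-1-{[2-(trimethylsilyl)ethoxy]methoxy}-1,2-dihydropyridin-3-yl}magnesium chloride (formed in the flask, not isolated) | C[Si](C)(C)CCOCOn1cc([C@]2(O[Si](CC)(CC)CC)CC[C@@H](O[Si](CC)(CC)CC)CC2)c(OCC[Si](C)(C)C)c([Mg]Cl)c1=O | intermediate
35 | 5-[cis-1,4-bis(triethylsilyloxy)cyclohexyl]-3-[(2E,4E,6E,8R)-8-{[(tert-butyldimethylsilyl)oxy]methyl}-1-hydroxydeca-2,4,6-trien-1-yl]-4-[2-(trimethylsilyl)ethoxy]-1-{[2-(trimethylsilyl)ethoxy]methoxy}pyridin-2(1H)-one (both C1'' epimers) | C[Si](C)(C)CCOCOn1cc([C@]2(O[Si](CC)(CC)CC)CC[C@@H](O[Si](CC)(CC)CC)CC2)c(OCC[Si](C)(C)C)c(C(O)/C=C/C=C/C=C/[C@@H](CC)CO[Si](C)(C)C(C)(C)C)c1=O | intermediate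
36 | 5-[cis-1,4-bis(triethylsilyloxy)cyclohexyl]-3-[(2E,4E,6E,8R)-8-{[(tert-butyldimethylsilyl)oxy]methyl}deca-2,4,6-trienoyl]-4-[2-(trimethylsilyl)ethoxy]-1-{[2-(trimethylsilyl)ethoxy]methoxy}pyridin-2(1H)-one | C[Si](C)(C)CCOCOn1cc([C@]2(O[Si](CC)(CC)CC)CC[C@@H](O[Si](CC)(CC)CC)CC2)c(OCC[Si](C)(C)C)c(C(=O)/C=C/C=C/C=C/[C@@H](CC)CO[Si](C)(C)C(C)(C)C)c1=O | intermediate
37 | 3-[(2E,4E,6E,8R)-8-(hydroxymethyl)deca-2,4,6-trienoyl]-1,4-dihydroxy-5-(cis-1,4-dihydroxycyclohexyl)pyridin-2(1H)-one | CC[C@H](/C=C/C=C/C=C/C(=O)c1c(O)c([C@]2(O)CC[C@@H](O)CC2)cn(O)c1=O)CO | target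

## Step count and least certain steps

Total: 24 steps. Longest linear sequence: 15 steps from 1 (steps 1, 2, 4 to 13, 22 to 24). The triflate (step 3) joins at step 4 and the chain branch (steps 14 to 21) joins at step 22.

**Step 5 (key step).** The most likely failure is diversion of singlet oxygen into the ene pathway at the C5'/C6' methylenes, with the hydroperoxides and the diene itself then dehydrogenating to the aromatic 5-phenylpyridine. The second risk is loss of the endoperoxide on work-up, by base-induced fragmentation at the C4' bridgehead hydrogen or by ionisation of the tertiary C1'–O bond, which is activated by the pyridine ring and the neighbouring alkene. The fallback abandons the peroxide and makes the C5–C1' bond and the carbinol in one step. It sets out from 5: bromine–lithium exchange (n-BuLi, THF, −78 °C) and addition of the aryllithium to 4-(triethylsilyloxy)cyclohexan-1-one F1 (from 4-hydroxycyclohexanone, Et3SiCl and imidazole). Equatorial attack on the ketone should favour the cis carbinol, cis-1-{6-(benzyloxy)-4-[2-(trimethylsilyl)ethoxy]pyridin-3-yl}-4-(triethylsilyloxy)cyclohexan-1-ol F2, which is separated from its trans isomer and silylated at the tertiary hydroxyl (Et3SiOTf, 2,6-lutidine). The fallback comes back to the route at 15. Its price is that the cis relation then rests on facial selectivity and a separation.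

**Step 3.** The most likely failure is loss of regiocontrol in the deprotonation of the O-triflyl allyl cation: removal of an α′-hydrogen in place of a γ-hydrogen gives the cross-conjugated dienyl triflate, which would place the pyridine on an inner diene carbon and make the key step deliver the wrong skeleton; the volatile triflate may also isomerise on storage. The fallback fixes the diene position by construction. It sets out from 5: borylation as in step 4 and coupling of boronate 9 with commercial 3-bromocyclohex-2-en-1-one give 3-{6-(benzyloxy)-4-[2-(trimethylsilyl)ethoxy]pyridin-3-yl}cyclohex-2-en-1-one F3. Condensation with tosylhydrazine gives the tosylhydrazone of that enone F4. Shapiro elimination (LDA, THF, −78 °C → rt), which removes an α′-proton and leaves the existing double bond in place, gives the diene. The fallback comes back at 10.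

**Step 10.** The most likely failure is incomplete or intermolecular benzyl transfer at the temperature needed, with crossover and C-benzylation, or thermal elimination of the tertiary silyloxy group. The fallback drops the rearrangement: starting from 16, hydrogenolysis of the O2 benzyl ether of the N-oxide (H2, Pd/C, EtOAc, rt) gives the 2-hydroxypyridine N-oxide, which is the tautomer of the N-hydroxypyridone, so it comes back at 18 and skips 17. It makes no new compound (F0). Its own risk is deoxygenation of the N-oxide before debenzylation.

**Step 22.** The most likely failure is slow exchange or decay of the metalated N-alkoxypyridone (attack of the alkylmagnesium reagent at C6 or on the N–O acetal), or sluggish 1,2-addition of an arylmagnesium flanked by two ortho substituents, leaving enolisation and conjugate addition to the trienal to compete. The fallback needs no metalated pyridone and forms the ketone directly by a carbonylative Stille coupling. From 29, Wittig reaction with 27 (toluene, 80 °C) gives (2E,4E,6R)-6-{[(tert-butyldimethylsilyl)oxy]methyl}octa-2,4-dienal F5. Takai-type stannyl olefination (CrCl2, Bu3SnCHBr2, LiI, THF/DMF) gives tributyl[(1E,3E,5E,7R)-7-{[(tert-butyldimethylsilyl)oxy]methyl}nona-1,3,5-trien-1-yl]stannane F6. Iodide 20, CO (1 atm) and F6 with Pd2(dba)3 and AsPh3 (zerovalent palladium, NMP, 50 °C) then give the ketone. The fallback sets out from 20 and 29 and comes back at 36, skipping 35.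

**Step 24.** The most likely failure is base-induced degradation of the trienone by the basic fluoride medium (E/Z isomerisation, conjugate addition of the alkoxides set free) before the slower fragmentations of the β-silylethyl ether and the N–O acetal are complete. The fallback changes the order so that no enone ever meets fluoride. It sets out from 35: treatment with Bu4NF in THF removes all five groups from the carbinol and gives 3-[(2E,4E,6E,8R)-1-hydroxy-8-(hydroxymethyl)deca-2,4,6-trien-1-yl]-1,4-dihydroxy-5-(cis-1,4-dihydroxycyclohexyl)pyridin-2(1H)-one F7. MnO2 in CH2Cl2/acetone then oxidises only the carbinol that is both allylic and attached to the heteroarene. The fallback comes back at 37.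

## Further compounds

F1 | step 5 | 4-(triethylsilyloxy)cyclohexan-1-one | O=C1CCC(O[Si](CC)(CC)CC)CC1
F2 | step 5 | cis-1-{6-(benzyloxy)-4-[2-(trimethylsilyl)ethoxy]pyridin-3-yl}-4-(triethylsilyloxy)cyclohexan-1-ol | C[Si](C)(C)CCOc1cc(OCc2ccccc2)ncc1[C@]1(O)CC[C@@H](O[Si](CC)(CC)CC)CC1
F3 | step 3 | 3-{6-(benzyloxy)-4-[2-(trimethylsilyl)ethoxy]pyridin-3-yl}cyclohex-2-en-1-one | C[Si](C)(C)CCOc1cc(OCc2ccccc2)ncc1C1=CC(=O)CCC1
F4 | step 3 | N'-(3-{6-(benzyloxy)-4-[2-(trimethylsilyl)ethoxy]pyridin-3-yl}cyclohex-2-en-1-ylidene)-4-methylbenzenesulfonohydrazide | C[Si](C)(C)CCOc1cc(OCc2ccccc2)ncc1C1=CC(=NNS(=O)(=O)c2ccc(C)cc2)CCC1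
F0 | step 10 | none | none
F5 | step 22 | (2E,4E,6R)-6-{[(tert-butyldimethylsilyl)oxy]methyl}octa-2,4-dienal | CC[C@@H](CO[Si](C)(C)C(C)(C)C)/C=C/C=C/C=O
F6 | step 22 | tributyl[(1E,3E,5E,7R)-7-{[(tert-butyldimethylsilyl)oxy]methyl}nona-1,3,5-trien-1-yl]stannane | CC[C@@H](CO[Si](C)(C)C(C)(C)C)/C=C/C=C/C=C/[Sn](CCCC)(CCCC)CCCC
F7 | step 24 | 3-[(2E,4E,6E,8R)-1-hydroxy-8-(hydroxymethyl)deca-2,4,6-trien-1-yl]-1,4-dihydroxy-5-(cis-1,4-dihydroxycyclohexyl)pyridin-2(1H)-one | CC[C@H](/C=C/C=C/C=C/C(O)c1c(O)c([C@]2(O)CC[C@@H](O)CC2)cn(O)c1=O)CO
A1 | alternative 1 | O-ethyl S-{[cis-4-(tert-butyldimethylsilyloxy)-1-(triethylsilyloxy)cyclohexyl](3,5-dioxopyrrolidin-2-yl)methyl} carbonodithioate | CCOC(=S)SC(C1NC(=O)CC1=O)[C@]2(O[Si](CC)(CC)CC)CC[C@@H](O[Si](C)(C)C(C)(C)C)CC2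
A2 | alternative 1 | 5-[cis-4-(tert-butyldimethylsilyloxy)-1-(triethylsilyloxy)cyclohexyl]piperidine-2,4-dione (racemic at C5, one enantiomer drawn) | O=C1CC(=O)[C@H](CN1)[C@]2(O[Si](CC)(CC)CC)CC[C@@H](O[Si](C)(C)C(C)(C)C)CC2
A3 | alternative 2 | tributyl[(1E,3E,5E,7R)-7-{[(tert-butyldimethylsilyl)oxy]methyl}nona-1,3,5-trien-1-yl]stannane | CC[C@H](/C=C/C=C/C=C/[Sn](CCCC)(CCCC)CCCC)CO[Si](C)(C)C(C)(C)C
A4 | alternative 2 | 1,4-bis(benzyloxy)-5-[cis-4-(tert-butyldimethylsilyloxy)-1-hydroxycyclohexyl]-3-iodopyridin-2(1H)-one | O=c1c(I)c(OCc2ccccc2)c([C@]3(O)CC[C@@H](O[Si](C)(C)C(C)(C)C)CC3)cn1OCc1ccccc1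
A5 | alternative 2 | 1,4-bis(benzyloxy)-3-[(2E,4E,6E,8R)-8-{[(tert-butyldimethylsilyl)oxy]methyl}deca-2,4,6-trienoyl]-5-[cis-4-(tert-butyldimethylsilyloxy)-1-hydroxycyclohexyl]pyridin-2(1H)-one | CC[C@H](/C=C/C=C/C=C/C(=O)c1c(OCc2ccccc2)c([C@]3(O)CC[C@@H](O[Si](C)(C)C(C)(C)C)CC3)cn(OCc4ccccc4)c1=O)CO[Si](C)(C)C(C)(C)C
A6 | alternative 3 | methyl 4,6-bis(benzyloxy)pyridine-3-carboxylate | COC(=O)c1cnc(OCc2ccccc2)cc1OCc1ccccc1
A7 | alternative 3 | [(1,3-dioxolane-2,2-diyl)di(ethane-2,1-diyl)]bis(magnesium bromide) | Br[Mg]CCC1(CC[Mg]Br)OCCO1
A8 | alternative 3 | 8-[4,6-bis(benzyloxy)pyridin-3-yl]-1,4-dioxaspiro[4.5]decan-8-ol | OC1(c2cnc(OCc3ccccc3)cc2OCc4ccccc4)CCC5(CC1)OCCO5
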